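Follow the solid.

solid substrate 1.5 M; partner 1.35 M; time 50 min

* target at 50 min, in percent of the solid substrate charged
* the change that raises the amount of target at 50 min, in percent of the solid substrate charged most ("none" if none brings more than 2 percentage points) (east / west / north-west / none)
* amount of target at 50 min, in percent of the solid substrate charged, after west

- percentages count the solid substrate that a species holds: one side product counts as two
- solid, in amounts per volume of the solution: solid substrate
- at the start none of the solid substrate is in solution
- run time (flask): 50 min

- east: doubling the solubility in step 2, all else as stated
- west: doubling the dissolution coefficient of step 2, all else as stated
- north-west: doubling the amount of partner, all else as stated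

    dissolved substrate + target → side product (k1 = 0.71 /M/min)
    solid substrate ⇌ dissolved substrate, rate k2*(cs2 - [dissolved substrate]) while solid is left; crystals form when [dissolved substrate] > cs2 (cs2 = 0.52 M, k2 = 0.10 /min)
    dissolved substrate + partner ⇌ target (K3 = 1.2 /M, k3 = 6.8 /M/min)
    partner ⇌ dormant form (K4 = 0.63, k4 = 0.033 /min)

Dissolution feeds a pool, dissolved substrate plus target. Counting its forward rate, with partner as charged, step 3 halves dissolved substrate in 0.076 min, far less than the run, so I held it at equilibrium, a pre-equilibrium. Each side product binds one partner, and what remains shares itself with the dormant form. So when all the substrate has become side product, free partner is 0.368 M. Multiplied by K3, that gives 0.442, the end lock: the late ratio [target]/[dissolved substrate].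

Control changes hands when the 1.5 M of solid has dissolved. Before that, I balanced the feed of step 2 against the loss by step 1. After it, the pool only loses.

My first way used the opening lock, 0.994, with partner as charged and shared with the dormant form. The balance put the pool at 0.319 M and the feed at 0.0360 M/min, so the 1.5 M lasted 41.6 min. Second-order loss at the end lock, with constant 0.302 /M/min, then brought the pool to 0.177 M at 50 min. That means target at 3.61%.

My second way used the end lock throughout. The pool stood at 0.316 M, the feed at 0.0301 M/min, the solid lasted 49.8 min, and target came to 6.45%.

The two parted, and I found the second cheating. The end lock counts partner as spent from the first minute, though at the start none of it is spent. That made the solid last longer than by the first way, and this way counted no decay after the solid. I kept 3.61%.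

The forecast gave 3.7%, a little above mine, then none for the best change and 2.2% after west. It held that “the solid runs out near 42 min”.

The simulation gave 3.65%, none and 1.97%. The 2 percentage points needed is more than the 1.5 points that north-west brought. The forecast's choice would fall if a run showed the north-west gain above 2 points.

At 50.0 min the flask read target 3.65% and dissolved substrate 8.54%, a ratio of 0.427 beside the end lock of 0.442. For the neighbour flask with 2.3 M of partner, the same balance gave an end lock of 1.14. That neighbour flask read dissolved substrate 4.17% and target 4.68%, a ratio of 1.12, and its answer to the first question was 4.68%.

The constants are assumed, and the outcome is calculated.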